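The X charged cannot leave a closed flask, so X and Z together should hold it, yet in the west run they summed to 98.6 % at 0.250 d and to 45.7 % at 3.00 d, and I took it that Z passes on into something unread.

all flasks: L 37 mM (held)

| charge | X | remark | time |
|---|---|---|---|
| west | 0.20 M | the very flask that is asked about, followed so far |  |
| north-west | 0.30 M | run made earlier |  |
| flask | 0.20 M |  | 6.0 d |

| run | time / d | Z / % | X / % |
|---|---|---|---|
| west | 0.250 | 32.0 | 66.6 |
| west | 0.833 | 67.3 | 18.9 |
| west | 1.25 | 69.7 | 5.5 |
| west | 2.00 | 60.2 | 0 |
| west | 3.00 | 45.7 | 0 |
| north-west | 0.417 | 42.5 | 53.7 |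
| north-west | 1.04 | 69.6 | 13.0 |
| north-west | 2.08 | 60.0 | 0.9 |
| north-west | 3.00 | 47.6 | 0.3 |
| north-west | 4.00 | 38.1 | 0 |

(each reading ± 1 percentage point)

- the numbers in the tables scatter by 1 percentage point (one standard deviation)
- at the start none of L is in solution

- the Z standing at 6.0 d, as a percentage of the X charged
- the change that raises the amount of Z at 6.0 d, in percent of the X charged most ("none" if none brings more than 2 percentage points) (delta / beta / none)
- amount of Z at 6.0 d, in percent of the X charged, after beta

- delta: doubling the saturation concentration of L, all else as stated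
- beta: doubling the transfer coefficient of L, all else as stated

The west and north-west recipes differ in X but share the saturation value of cL, and X read 0 % in the west run at 2.00 d, so from there Z had no visible source and I treated its fall as pseudo-first-order at steady dissolved L. But the two late slopes differed: the west pair from 2.00 d to 3.00 d gave 0.276 d⁻¹, while the later north-west pair from 3.00 d to 4.00 d gave 0.223 d⁻¹, which is lower. I carried this later figure as the late decay constant of Z, the rate per unit of Z at which Z falls late in a run. Applied to the west reading at 3.00 d, it gave me 23.4 % at 6.0 d.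

The forecast stood somewhat above my figure, with 24 %, best choice none and 24 % after beta, holding that “Faster transfer only shortens the early phase”.

The flask gave Z at 26.4 %, with none as the best choice: delta moved Z by −16 percentage points, and beta moved it by −1.8 points, to 24.6 %.

    X + D → Z (k = 3.40 M⁻¹ h⁻¹)
    2 D → Q (k = 0.810 M⁻¹ h⁻¹)
    Z ⇌ G (K = 0.350, k = 0.00960 h⁻¹)
    D + Z → J (k = 0.290 M⁻¹ h⁻¹)
    L ⇌ D, rate k5*(csat - [D]) (kL = 0.930 h⁻¹)

Z in the flask stood at 46.6 % at 3.00 d, and the carried constant took that to 23.9 % at 6.0 d, less than the 26.4 % the flask held, while cD read 0.0340 M and then 0.0344 M and G fell from 16.8 % to 12.0 %. Carried from 26.4 % onward, the same constant gave 10.8 % for the neighbouring flask, this same flask read at 10 d, and that flask held Z at 13.6 %.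

The runs were computed on assumed constants; noise was put on by code.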